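**Strategy.** Ring A (C1 acyl, C2 OH, C4 OMe, C5 aryloxy) is not taken from an arene. Its oxygens at C2 and C4 are 1,3-related, with the cinnamoyl group on C1 and the ether to ring C on C5, which is the pattern of a 4-acyl-6-aryloxycyclohexane-1,3-dione. A styryl 1,3-diketone (ring B, C1–C3) and a 2-(4-iodophenoxy)acrylate (C4–C6, ring C) are therefore joined in one base-mediated Michael–Claisen annulation that forms C1–C6 and C3–C4. In the saturated ring the two oxygens differ (free enol at C4, chelated enol at C2), so C4 is methylated before DDQ aromatisation. A Heck coupling at the iodide then adds ring D, and acid removes the MOM groups.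

Key step: step 5

Remark on the chemistry: 12 and 13 are mobile keto–enol mixtures, each drawn as one tautomer; the boron chelates 4 and 5 are drawn as dibutoxyboron diketonates, the simplest defined form of the species present.

**Step 1**
Reactants: 1 4-hydroxybenzaldehyde
Product: 2 4-(methoxymethoxy)benzaldehyde
Conditions: MOMCl, K2CO3, acetone, 0 °C to rt
Reagents that add atoms: chloromethyl methyl ether (MOMCl), COCCl
Why: Williamson-type O-alkylation of the phenoxide by the reactive α-chloro ether gives the MOM acetal, which withstands the strong base of step 5 and leaves under mild acid at the end.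

**Step 2**
Reactants: 2 4-(methoxymethoxy)benzaldehyde; 3 acetylacetone (pentane-2,4-dione, threefold excess)
Product: 6 (E)-6-[4-(methoxymethoxy)phenyl]hex-5-ene-2,4-dione, via acetylacetone dibutoxyboron chelate 4 (not isolated), via styryl diketone dibutoxyboron chelate 5 (not isolated)
Conditions: B2O3, B(On-Bu)3, n-BuNH2 (cat.), EtOAc, 70 °C; then 0.5 M HCl, 40 °C, brief
Reagents that add atoms: none
Why: Boron-templated aldol condensation of the Pabon type: chelation ties up the central carbon so the amine-catalysed condensation takes place at a methyl group, the excess of 3 limits it to one arm, E1cB dehydration gives the E styryl ketone, and brief dilute aqueous acid without alcohol frees the diketone while the MOM acetal stays on.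

**Step 3**
Reactants: 7 4-iodophenol
Product: 8 methyl 2-(4-iodophenoxy)acetate
Conditions: BrCH2CO2Me, K2CO3, acetone, reflux
Reagents that add atoms: methyl bromoacetate, COC(=O)CBr
Why: Williamson ether synthesis by SN2 displacement of the activated primary bromide by the phenoxide.

**Step 4**
Reactants: 8 methyl 2-(4-iodophenoxy)acetate
Product: 10 methyl 2-(4-iodophenoxy)prop-2-enoate, via sodium enolate of the oxalyl ester 9 (not isolated)
Conditions: (CO2Me)2, NaOMe, THF, 0 °C to rt; then aq. HCHO, K2CO3, rt
Reagents that add atoms: formaldehyde, C=O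
Why: Oxalate-mediated α-methylenation of an ester: crossed Claisen condensation with dimethyl oxalate gives a stabilised enolate that adds formaldehyde, and the aldolate transfers the oxalyl group to oxygen and expels methyl oxalate by E1cB to leave the α-methylene ester.

**Step 5**
Reactants: 6 (E)-6-[4-(methoxymethoxy)phenyl]hex-5-ene-2,4-dione; 10 methyl 2-(4-iodophenoxy)prop-2-enoate
Product: 12 4-(4-iodophenoxy)-6-{(E)-3-[4-(methoxymethoxy)phenyl]prop-2-enoyl}cyclohexane-1,3-dione (racemic mixture of epimers/enol tautomers), via Michael adduct 11 (not isolated)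
Conditions: KOt-Bu (3 equiv), THF, 0 °C to 40 °C; then 1 M HCl, 0 °C
Reagents that add atoms: none
Why: Proposed new method: with all of 6 held as its potassium diketonate (whose own cinnamoyl group is thereby switched off as an acceptor), the central carbon should add to the unsubstituted CH2 terminus of the captodative acrylate 10 in a Michael addition, and proton transfer gives the diketonate of 11 (C1–C6 bond). Excess tert-butoxide then reversibly deprotonates the only enolisable terminus, the methyl group, and this carbon attacks the α-aryloxy ester in a 6-(enolendo)-exo-trig Claisen (Dieckmann-type) closure that forms C3–C4 and ring A; expulsion of methoxide followed by immediate deprotonation of the new ring 1,3-dione is the one irreversible event and should drain the reversible side equilibria (retro-Michael, O-acylation to the enol lactone, unproductive ester enolate). The closest known reaction types are the consecutive Michael–Claisen synthesis of cyclohexane-1,3-diones from methyl ketones plus acrylates and the terminal acylation of β-diketone dianions by esters; a 1,3-diketone donor combined with a 2-aryloxyacrylate has not been shown. The two new stereocentres, C1 and C5 of ring A, both lie α to carbonyl groups, so they form without control as an equilibrating mixture of epimers and enols, which is harmless because step 7 removes both. The selectivity needed is C-acylation through the methyl carbon: the cinnamoyl side has no α-hydrogen, closure from the central carbon would give a four-membered ring, and the aryloxy group sits α (never β) to a carbanion-stabilising carbonyl, so it cannot be expelled by E1cB.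

**Step 6**
Reactants: 12 4-(4-iodophenoxy)-6-{(E)-3-[4-(methoxymethoxy)phenyl]prop-2-enoyl}cyclohexane-1,3-dione
Product: 13 (E)-1-[2-hydroxy-5-(4-iodophenoxy)-4-methoxycyclohexa-1,3-dien-1-yl]-3-[4-(methoxymethoxy)phenyl]prop-2-en-1-one (racemic at C5; chelated enol form)
Conditions: TMSCHN2 (1.05 equiv), MeOH/toluene, 0 °C
Reagents that add atoms: trimethylsilyldiazomethane, C[Si](C)(C)C=[N+]=[N-]
Why: Diazoalkane O-methylation of a cyclic 1,3-dione: the free, most acidic enol oxygen at C4 is methylated, whereas the C2 oxygen is held in a hydrogen-bonded chelate with the side-chain carbonyl, and the product is the more conjugated vinylogous ester.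

**Step 7**
Reactants: 13 (E)-1-[2-hydroxy-5-(4-iodophenoxy)-4-methoxycyclohexa-1,3-dien-1-yl]-3-[4-(methoxymethoxy)phenyl]prop-2-en-1-one
Product: 14 (E)-1-[2-hydroxy-5-(4-iodophenoxy)-4-methoxyphenyl]-3-[4-(methoxymethoxy)phenyl]prop-2-en-1-one
Conditions: DDQ (1.05 equiv), 1,4-dioxane, rt
Reagents that add atoms: none
Why: DDQ dehydrogenation: hydride abstraction from C6 of the dienol gives a cation stabilised by the oxygens at C2 and C4, loss of the C5 proton aromatises ring A with the aryloxy group retained, and the remaining labile stereocentre disappears.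

**Step 8**
Reactants: 14 (E)-1-[2-hydroxy-5-(4-iodophenoxy)-4-methoxyphenyl]-3-[4-(methoxymethoxy)phenyl]prop-2-en-1-one
Product: 15 (E)-1-[5-(4-iodophenoxy)-4-methoxy-2-(methoxymethoxy)phenyl]-3-[4-(methoxymethoxy)phenyl]prop-2-en-1-one
Conditions: NaH, MOMCl, DMF, 0 °C
Reagents that add atoms: chloromethyl methyl ether (MOMCl), COCCl
Why: Williamson-type O-alkylation of the sodium phenoxide, which stays as the open chalcone, removes the acidic chelated OH so that neither flavanone closure nor oxa-Michael addition to the vinyl ketone can interfere in step 12.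

**Step 9**
Reactants: 16 2,4-dihydroxybenzaldehyde
Product: 17 2,4-bis(methoxymethoxy)benzaldehyde
Conditions: NaH, MOMCl, DMF, 0 °C to rt
Reagents that add atoms: chloromethyl methyl ether (MOMCl), COCCl
Why: Williamson-type O-alkylation of both phenoxides; full deprotonation with NaH also brings the chelated 2-OH into reaction.

**Step 10**
Reactants: 17 2,4-bis(methoxymethoxy)benzaldehyde
Product: 18 1-[2,4-bis(methoxymethoxy)phenyl]prop-2-en-1-ol (racemic)
Conditions: CH2=CHMgBr, THF, −78 to 0 °C; then aq. NH4Cl
Reagents that add atoms: vinylmagnesium bromide, C=C[Mg]Br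
Why: Grignard 1,2-addition to the aldehyde; the carbinol centre forms as a racemate and is removed by the oxidation in step 11.

**Step 11**
Reactants: 18 1-[2,4-bis(methoxymethoxy)phenyl]prop-2-en-1-ol
Product: 19 1-[2,4-bis(methoxymethoxy)phenyl]prop-2-en-1-one
Conditions: MnO2, CH2Cl2, rt
Reagents that add atoms: none
Why: MnO2 oxidation of a doubly activated (allylic and benzylic) alcohol under neutral conditions that leave the MOM acetals intact; the enone is used at once to avoid polymerisation.

**Step 12**
Reactants: 15 (E)-1-[5-(4-iodophenoxy)-4-methoxy-2-(methoxymethoxy)phenyl]-3-[4-(methoxymethoxy)phenyl]prop-2-en-1-one; 19 1-[2,4-bis(methoxymethoxy)phenyl]prop-2-en-1-one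
Product: 20 (E)-1-[2,4-bis(methoxymethoxy)phenyl]-3-{4-[2-methoxy-4-(methoxymethoxy)-5-{(E)-3-[4-(methoxymethoxy)phenyl]prop-2-enoyl}phenoxy]phenyl}prop-2-en-1-one
Conditions: Pd(OAc)2 (5 mol %), n-Bu4NCl, NaHCO3, DMF, 60 °C
Reagents that add atoms: none
Why: Mizoroki–Heck reaction under Jeffery conditions: zerovalent palladium formed in situ inserts into the C–I bond, the aryl group adds to the unsubstituted terminus of the vinyl ketone, and syn β-hydride elimination gives the E enone, while the 1,2-disubstituted enone already present inserts far more slowly.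

**Step 13**
Reactants: 20 (E)-1-[2,4-bis(methoxymethoxy)phenyl]-3-{4-[2-methoxy-4-(methoxymethoxy)-5-{(E)-3-[4-(methoxymethoxy)phenyl]prop-2-enoyl}phenoxy]phenyl}prop-2-en-1-one
Product: 21 (E)-1-(2,4-dihydroxyphenyl)-3-[4-(4-hydroxy-2-methoxy-5-{(E)-3-(4-hydroxyphenyl)prop-2-enoyl}phenoxy)phenyl]prop-2-en-1-one (target)
Conditions: 3 M HCl, MeOH/THF, 45 °C
Reagents that add atoms: none
Why: Acid-catalysed acetal exchange with methanol removes all four MOM groups as dimethoxymethane; the aryl methyl ether, the diaryl ether and both E enones are stable, and closure of the 2'-hydroxychalcones to flavanones is slow at this temperature.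

**Compound list**

1 | 4-hydroxybenzaldehyde | O=Cc1ccc(O)cc1 | starting material
2 | 4-(methoxymethoxy)benzaldehyde | COCOc1ccc(C=O)cc1 | intermediate
3 | acetylacetone (pentane-2,4-dione) | CC(=O)CC(C)=O | starting material
4 | 2,2-dibutoxy-4,6-dimethyl-1,3,2-dioxaborinine chelate of acetylacetone | CCCCO[B-]1(OCCCC)OC(C)=CC(C)=[O+]1 | intermediate (not isolated)
5 | 2,2-dibutoxy-4-methyl-6-{(E)-2-[4-(methoxymethoxy)phenyl]ethenyl}-1,3,2-dioxaborinine chelate | CCCCO[B-]1(OCCCC)OC(C)=CC(/C=C/c2ccc(OCOC)cc2)=[O+]1 | intermediate (not isolated)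
6 | (E)-6-[4-(methoxymethoxy)phenyl]hex-5-ene-2,4-dione | CC(=O)CC(=O)/C=C/c1ccc(OCOC)cc1 | intermediate
7 | 4-iodophenol | Oc1ccc(I)cc1 | starting material
8 | methyl 2-(4-iodophenoxy)acetate | COC(=O)COc1ccc(I)cc1 | intermediate
9 | sodium enolate of dimethyl 2-(4-iodophenoxy)-3-oxobutanedioate | COC(=O)C([O-])=C(Oc1ccc(I)cc1)C(=O)OC.[Na+] | intermediate (not isolated)
10 | methyl 2-(4-iodophenoxy)prop-2-enoate | C=C(Oc1ccc(I)cc1)C(=O)OC | intermediate
11 | methyl (E)-4-acetyl-2-(4-iodophenoxy)-7-[4-(methoxymethoxy)phenyl]-5-oxohept-6-enoate (diastereomer mixture, present as its potassium enolate) | COC(=O)C(Oc1ccc(I)cc1)CC(C(C)=O)C(=O)/C=C/c1ccc(OCOC)cc1 | intermediate (not isolated)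
12 | 4-(4-iodophenoxy)-6-{(E)-3-[4-(methoxymethoxy)phenyl]prop-2-enoyl}cyclohexane-1,3-dione (racemic, epimers and enol forms) | O=C1CC(=O)C(Oc2ccc(I)cc2)CC1C(=O)/C=C/c1ccc(OCOC)cc1 | intermediate
13 | (E)-1-[2-hydroxy-5-(4-iodophenoxy)-4-methoxycyclohexa-1,3-dien-1-yl]-3-[4-(methoxymethoxy)phenyl]prop-2-en-1-one (racemic) | COC1=CC(O)=C(C(=O)/C=C/c2ccc(OCOC)cc2)CC1Oc1ccc(I)cc1 | intermediate
14 | (E)-1-[2-hydroxy-5-(4-iodophenoxy)-4-methoxyphenyl]-3-[4-(methoxymethoxy)phenyl]prop-2-en-1-one | COc1cc(O)c(C(=O)/C=C/c2ccc(OCOC)cc2)cc1Oc1ccc(I)cc1 | intermediate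
15 | (E)-1-[5-(4-iodophenoxy)-4-methoxy-2-(methoxymethoxy)phenyl]-3-[4-(methoxymethoxy)phenyl]prop-2-en-1-one | COCOc1cc(OC)c(Oc2ccc(I)cc2)cc1C(=O)/C=C/c1ccc(OCOC)cc1 | intermediate
16 | 2,4-dihydroxybenzaldehyde | O=Cc1ccc(O)cc1O | starting material
17 | 2,4-bis(methoxymethoxy)benzaldehyde | COCOc1ccc(C=O)c(OCOC)c1 | intermediate
18 | 1-[2,4-bis(methoxymethoxy)phenyl]prop-2-en-1-ol (racemic) | C=CC(O)c1ccc(OCOC)cc1OCOC | intermediate
19 | 1-[2,4-bis(methoxymethoxy)phenyl]prop-2-en-1-one | C=CC(=O)c1ccc(OCOC)cc1OCOC | intermediate
20 | (E)-1-[2,4-bis(methoxymethoxy)phenyl]-3-{4-[2-methoxy-4-(methoxymethoxy)-5-{(E)-3-[4-(methoxymethoxy)phenyl]prop-2-enoyl}phenoxy]phenyl}prop-2-en-1-one | COCOc1ccc(C(=O)/C=C/c2ccc(Oc3cc(C(=O)/C=C/c4ccc(OCOC)cc4)c(OCOC)cc3OC)cc2)c(OCOC)c1 | intermediate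
21 | (E)-1-(2,4-dihydroxyphenyl)-3-[4-(4-hydroxy-2-methoxy-5-{(E)-3-(4-hydroxyphenyl)prop-2-enoyl}phenoxy)phenyl]prop-2-en-1-one | COc1cc(O)c(C(=O)/C=C/c2ccc(O)cc2)cc1Oc1ccc(/C=C/C(=O)c2ccc(O)cc2O)cc1 | target

**Total step count:** 13

**Longest linear sequence:** 8 steps (1, 2, 5, 6, 7, 8, 12, 13; the arm 3, 4 joining at step 5 is equally long).

**Steps most likely to fail**

Step 5 (the one step beyond known chemistry). The second C–C bond may not form: the adduct rests as its diketonate, the α-aryloxy ester is deprotonated in preference to the methyl group, and retro-Michael cleavage, acrylate polymerisation or Michael closure of the ester enolate onto the cinnamoyl group take over. The fallback takes ring A from an arene by known reactions; it sets out from aldehyde 2 and returns at 14. Commercial methoxyhydroquinone is C-acetylated ortho to one hydroxyl and para to the methoxy group (AcOH, BF3·OEt2, 90 °C, Friedel–Crafts acylation) to give 1-(2,5-dihydroxy-4-methoxyphenyl)ethanone F1. Chan–Lam coupling of its free 5-OH with (4-iodophenyl)boronic acid (Cu(OAc)2, pyridine, 4 Å sieves, CH2Cl2, air, rt; the chelated 2-OH and the C–I bond do not react) gives 1-[2-hydroxy-5-(4-iodophenoxy)-4-methoxyphenyl]ethanone F2. Claisen–Schmidt condensation of F2 with 2 (KOH, EtOH, rt) gives 14.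

Step 6. Regiocontrol may be lost, with methylation at the C2 or side-chain oxygen, or the diazoalkane may undergo dipolar cycloaddition to an enone. The fallback reverses the order of events; it sets out from 12 and returns at 14. The trione 12 is dehydrogenated first (DDQ, 1,4-dioxane, rt) to (E)-1-[2,4-dihydroxy-5-(4-iodophenoxy)phenyl]-3-[4-(methoxymethoxy)phenyl]prop-2-en-1-one F3. Its free 4-OH is then methylated selectively (Me2SO4, 1.05 equiv, K2CO3, acetone, rt), because the 2-OH is hydrogen-bonded to the ketone and much less nucleophilic.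

Step 7. Dehydrogenation may stall, or excess DDQ may over-oxidise the freshly formed 2'-hydroxychalcone by oxidative cyclisation towards a flavone or aurone. The fallback uses selenoxide elimination instead of hydride abstraction; it sets out from 13 and returns at 14. The doubly activated C1 of 13 is selenenylated (PhSeCl, pyridine, CH2Cl2, 0 °C) to 4-(4-iodophenoxy)-3-methoxy-6-{(E)-3-[4-(methoxymethoxy)phenyl]prop-2-enoyl}-6-(phenylselanyl)cyclohex-2-en-1-one F4. Oxidation (H2O2, CH2Cl2, 0 °C to rt) triggers syn elimination towards C6, and the resulting cyclohexadienone tautomerises to phenol 14.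

**Further compounds**

F1 | step 5 | 1-(2,5-dihydroxy-4-methoxyphenyl)ethanone | CC(=O)c1cc(O)c(OC)cc1O
F2 | step 5 | 1-[2-hydroxy-5-(4-iodophenoxy)-4-methoxyphenyl]ethanone | CC(=O)c1cc(Oc2ccc(I)cc2)c(OC)cc1O
F3 | step 6 | (E)-1-[2,4-dihydroxy-5-(4-iodophenoxy)phenyl]-3-[4-(methoxymethoxy)phenyl]prop-2-en-1-one | O=C(/C=C/c1ccc(OCOC)cc1)c1cc(Oc2ccc(I)cc2)c(O)cc1O
F4 | step 7 | 4-(4-iodophenoxy)-3-methoxy-6-{(E)-3-[4-(methoxymethoxy)phenyl]prop-2-enoyl}-6-(phenylselanyl)cyclohex-2-en-1-one (diastereomer mixture) | COC1=CC(=O)C([Se]c2ccccc2)(C(=O)/C=C/c2ccc(OCOC)cc2)CC1Oc1ccc(I)cc1
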